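The route rests on one disconnection. The 2,5-dihydrofuran ring B (O1–C8–C7=C6–C5, carotenoid numbering), fused to cyclohexane ring A, is an isomer of a C6=C7=C8 allene whose neighbour C5 carries a tertiary hydroxyl. A cationic gold catalyst forms O1–C8 in a single 5-endo closure and turns the allene axis into the C8 centre. No Brønsted acid is present that could ionise the bis-allylic C8–O1 bond. The precursor is a C15 vinylidenecyclohexanol (3R,5R,6S; acetates at C3 and C11), obtained from a syn-epoxy enyne by anti-SN2' copper hydride reduction. A Wittig union with a C15 aldehyde ester and a redox adjustment then complete the C30 apocarotenal.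

Key step: step 10

Remark 1: by CIP analysis the target is all-E and (3R,5R,8R). C3–O and C5–O1 are cis on ring A and H8 is cis to the C5 methyl, so C3 must come from the (4R)-hydroxy enone, the series antipodal to natural 3-hydroxy carotenoids.
Remark 2: ethyl (2E)-4-(diethoxyphosphoryl)-2-methylbut-2-enoate is taken as a catalogue compound (otherwise one Arbuzov step from ethyl 4-bromo-2-methylbut-2-enoate).

Step 1
Reactants: 1 ketoisophorone (2,6,6-trimethylcyclohex-2-ene-1,4-dione)
Product: 2 (4R)-4-hydroxy-2,6,6-trimethylcyclohex-2-en-1-one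
Conditions: RuCl[(R,R)-TsDPEN](p-cymene) (1 mol %), KOt-Bu (1 mol %), i-PrOH, 20 °C
Reagents that add atoms: none
Why: Noyori asymmetric transfer hydrogenation should reduce only the open C4 carbonyl (C1 is flanked by the gem-dimethyl carbon and the methyl-bearing alkene carbon), and the CH/π contact between the p-cymene ligand and the enone π system, as with aryl and alkenyl ketones, directs hydride from the (R,R) catalyst to the face that gives the (4R) carbinol, the future C3.

Step 2
Reactants: 2 (4R)-4-hydroxy-2,6,6-trimethylcyclohex-2-en-1-one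
Product: 3 (4R)-4-(tert-butyldimethylsilyloxy)-2,6,6-trimethylcyclohex-2-en-1-one
Conditions: TBSCl, imidazole, DMF, rt
Reagents that add atoms: tert-butyldimethylsilyl chloride, CC(C)(C)[Si](C)(C)Cl
Why: Imidazole-promoted silylation of a secondary alcohol, chosen because the silyl ether withstands hydride, enolate and palladium chemistry and leaves the carbinol centre untouched.

Step 3
Reactants: 3 (4R)-4-(tert-butyldimethylsilyloxy)-2,6,6-trimethylcyclohex-2-en-1-one
Product: 5 (4S)-4-(tert-butyldimethylsilyloxy)-2,6,6-trimethylcyclohex-1-en-1-yl triflate, via lithium enolate 4 (not isolated)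
Conditions: LiBH(s-Bu)3 (1.05 equiv), THF, −78 °C; then PhNTf2, −78 °C to rt
Reagents that add atoms: N-phenylbis(trifluoromethanesulfonimide), O=S(=O)(N(c1ccccc1)S(=O)(=O)C(F)(F)F)C(F)(F)F
Why: Reductive enol triflate formation: the bulky borohydride adds 1,4 to the enone, whose carbonyl is too hindered for 1,2-attack, the tetrasubstituted lithium enolate forms regiospecifically and is trapped on oxygen by the triflimide, and the silyloxy group sits γ to the enolate carbon so that it cannot be expelled (the descriptor changes to 4S by ranking only).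

Step 4
Reactants: 5 (4S)-silyloxy cyclohexenyl triflate; 6 (E)-3-methylpent-2-en-4-yn-1-ol
Product: 7 (2E)-5-[(4S)-4-(tert-butyldimethylsilyloxy)-2,6,6-trimethylcyclohex-1-en-1-yl]-3-methylpent-2-en-4-yn-1-ol
Conditions: PdCl2(PPh3)2 (5 mol %), CuI (10 mol %), i-Pr2NH, DMF (degassed), 45 °C
Reagents that add atoms: none
Why: Sonogashira coupling of a vinyl triflate with a terminal alkyne, known for hindered 2,6,6-trimethylcyclohexenyl triflates, joins C6 to C7, tolerates the free primary alcohol and keeps the E geometry of C9=C10.

Step 5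
Reactants: 7 C15 dienynol (C3-OTBS, C11-OH)
Product: 8 C15 dienynyl acetate (C3-OTBS, C11-OAc)
Conditions: Ac2O, pyridine, DMAP (cat.), CH2Cl2, 0 °C to rt
Reagents that add atoms: acetic anhydride, CC(=O)OC(C)=O
Why: Routine O-acetylation; the acetate removes the only allylic hydroxyl that could capture the vanadium catalyst of step 7 and is the later leaving group at C11.

Step 6
Reactants: 8 C15 dienynyl acetate (C3-OTBS, C11-OAc)
Product: 9 (2E)-5-[(4S)-4-hydroxy-2,6,6-trimethylcyclohex-1-en-1-yl]-3-methylpent-2-en-4-yn-1-yl acetate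
Conditions: HF·pyridine, THF, 0 °C to rt
Reagents that add atoms: none
Why: Fluoride-driven cleavage of the silyl ether under mildly acidic buffered conditions that leave the allylic acetate and the dienyne untouched, which frees the C3 hydroxyl as directing group.

Step 7
Reactants: 9 C3-hydroxy dienynyl acetate
Product: 10 (3R,5R,6R)-5,6-epoxy-7,8-didehydro C15 acetate with the oxirane oxygen cis to C3-OH
Conditions: VO(acac)2 (5 mol %), t-BuOOH (decane, 1.5 equiv), toluene, 0 °C to rt
Reagents that add atoms: tert-butyl hydroperoxide, CC(C)(C)OO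
Why: Vanadium-catalysed hydroxyl-directed epoxidation of a cyclic homoallylic alcohol: the C3 vanadate ester carries the peroxide to its own face of C5=C6, so C5 (R) and C6 (R) are set cis to C3-O, while C9=C10 has no free hydroxyl nearby and is poorer in electrons.

Step 8
Reactants: 10 syn-epoxy alcohol
Product: 11 (3R,5R,6R)-syn-epoxy enyne diacetate
Conditions: Ac2O, pyridine, DMAP (cat.), CH2Cl2, 0 °C
Reagents that add atoms: acetic anhydride, CC(=O)OC(C)=O
Why: Routine O-acetylation under basic conditions that do not open the propargylic oxirane; it keeps the secondary alcohol from consuming silane and binding copper in step 9 and is removed without an extra step by the hydride of step 14.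

Step 9
Reactants: 11 syn-epoxy enyne diacetate
Product: 13 (3R,5R,6S)-allenol diacetate (free C5-OH; H8 anti to C5-O), via C5 diethoxymethylsilyl ether 12 (not isolated)
Conditions: (IPr)CuCl (5 mol %), NaOt-Bu (5 mol %), (EtO)2MeSiH (2 equiv), toluene, 0 °C; then NH4F, MeOH, rt
Reagents that add atoms: none
Why: Copper hydride catalysed SN2' reduction of a propargylic oxirane: syn hydrocupration (H to C8, Cu to C7) followed by anti β-elimination of the C6–O bond puts hydride on the face opposite the oxirane and so sets the (6S) axis with H8 anti to C5–O, whereas aluminium hydrides that bind the oxirane oxygen deliver hydride syn and would give the wrong axis, and the silane/copper system leaves acetates alone.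

Step 10
Reactants: 13 (3R,5R,6S)-allenol diacetate
Product: 14 (3R,5R,8R)-C15 furanoid diacetate, that is (2E)-3-[(2R,6R,7aR)-6-acetoxy-4,4,7a-trimethyl-2,4,5,6,7,7a-hexahydro-1-benzofuran-2-yl]but-2-en-1-yl acetate
Conditions: Ph3PAuNTf2 (2 mol %), THF, −20 to 0 °C; Et3N quench
Reagents that add atoms: none
Why: Cationic monovalent gold binds the C7=C8 π bond on the side away from the C5 hydroxyl, the oxygen adds anti to C8, and protodeauration of the C7–Au bond gives C7–H and releases the catalyst. This is the known gold-catalysed cycloisomerisation of α-hydroxyallenes to 2,5-dihydrofurans. The one new ring (ring B, O1–C8–C7=C6–C5) closes in the 5-endo-trig mode, which is unstrained for an allene since the lobes of the C7=C8 π bond point within the plane defined by C5, C6 and C7. C8 is controlled by the allene axis alone: H8 and C9 stay on their own sides of that plane, so the (6S) axis becomes 8R with H8 cis to the C5 methyl. The step needs O-attack to outrun both loss of the axis through a gold-bound allyl cation and Nazarov-type closure of the vinylallene (C6 to C10); ring A holds the hydroxyl next to C8, C6 lies between two quaternary carbons, and the E C9=C10 bond keeps the C11 oxygen out of reach. The donor solvent, the low temperature and the amine quench protect the axis and the acid-labile C8–O1 bond.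

Step 11
Reactants: 14 (3R,5R,8R)-C15 furanoid diacetate
Product: 15 C15 furanoid triphenylphosphonium tetrafluoroborate (P at C11, C3-OAc kept)
Conditions: Pd(PPh3)4 (5 mol %), PPh3 (1.1 equiv), NaBF4 (1.5 equiv), MeCN, 40 °C
Reagents that add atoms: triphenylphosphine, c1ccc(cc1)P(c1ccccc1)c1ccccc1; sodium tetrafluoroborate, [Na+].F[B-](F)(F)F
Why: Tsuji-Trost type allylic substitution with triphenylphosphine as the nucleophile: zerovalent palladium ionises only the primary allylic C11 acetate, the phosphine attacks the unhindered C11 terminus of the π-allyl complex, sodium tetrafluoroborate removes acetate as its sodium salt, and the neutral medium avoids the acid that the usual phosphine hydrobromide method would bring to the C8–O1 bond.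

Step 12
Reactants: 16 (2E,4E,6E)-2,7-dimethylocta-2,4,6-trienedial; 17 ethyl (2E)-4-(diethoxyphosphoryl)-2-methylbut-2-enoate
Product: 19 ethyl (2E,4E,6E,8E,10E)-2,6,11-trimethyl-12-oxododeca-2,4,6,8,10-pentaenoate, via sodium phosphonate anion 18 (not isolated)
Conditions: 17, NaN(SiMe3)2, THF, −78 °C; added to 16 (2.5 equiv), −78 to 0 °C
Reagents that add atoms: none
Why: Horner-Wadsworth-Emmons olefination of one aldehyde of the symmetrical dialdehyde, kept in excess to favour mono-olefination, forms C11'=C12' with the E selectivity typical of stabilised phosphonate anions.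

Step 13
Reactants: 15 C15 furanoid phosphonium tetrafluoroborate; 19 C15 aldehyde ester
Product: 21 ethyl (all-E,3R,5R,8R)-3-acetoxy-5,8-epoxy-5,8-dihydro-8'-apo-β-caroten-8'-oate, via allylic ylide 20 (not isolated)
Conditions: NaN(SiMe3)2 (1.0 equiv), THF, −78 °C; then 19, −78 to 0 °C; then EtOAc, 70 °C, dark, argon
Reagents that add atoms: none
Why: Wittig olefination of an α-methyl enal by a semi-stabilised allylic ylide forms C11=C12, the ylide is made cold and trapped at once to avoid loss of the C8 alkoxide, and the sterically strained 11Z isomer should relax to all-E on gentle heating, as is usual for this hindered position in carotenoids.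

Step 14
Reactants: 21 C30 acetoxy ester
Product: 22 (all-E,3R,5R,8R)-5,8-epoxy-5,8-dihydro-8'-apo-β-carotene-3,8'-diol
Conditions: i-Bu2AlH (5 equiv), CH2Cl2, −78 °C; aq. potassium sodium tartrate
Reagents that add atoms: none
Why: Hydride reduction with diisobutylaluminium hydride takes the conjugated ester to the primary allylic alcohol and cleaves the C3 acetate in the same operation, and the cold aprotic conditions with a tartrate work-up leave ring B and its C8 centre alone.

Step 15
Reactants: 22 C30 diol
Product: 23 (all-E,3R,5R,8R)-3-hydroxy-5,8-epoxy-5,8-dihydro-8'-apo-β-caroten-8'-al (target)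
Conditions: MnO2 (activated, excess), CH2Cl2, rt, dark
Reagents that add atoms: none
Why: Manganese dioxide oxidises only the polyene-conjugated allylic alcohol to the enal, so the isolated secondary C3 hydroxyl and all stereocentres remain.

Compound list
1 | ketoisophorone | CC1=CC(=O)CC(C)(C)C1=O | starting material
2 | (4R)-4-hydroxy-2,6,6-trimethylcyclohex-2-en-1-one | O=C1C(C)(C)C[C@@H](O)C=C1C | intermediate
3 | (4R)-4-(tert-butyldimethylsilyloxy)-2,6,6-trimethylcyclohex-2-en-1-one | O=C1C(C)(C)C[C@@H](O[Si](C)(C)C(C)(C)C)C=C1C | intermediate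
4 | lithium enolate of the 1,4-reduced ketone | CC1=C([O-])C(C)(C)C[C@@H](O[Si](C)(C)C(C)(C)C)C1.[Li+] | intermediate
5 | (4S)-4-(tert-butyldimethylsilyloxy)-2,6,6-trimethylcyclohex-1-en-1-yl triflate | CC1=C(OS(=O)(=O)C(F)(F)F)C(C)(C)C[C@@H](O[Si](C)(C)C(C)(C)C)C1 | intermediate
6 | (E)-3-methylpent-2-en-4-yn-1-ol | C#C/C(C)=C/CO | starting material
7 | C15 dienynol, C3-OTBS, C11-OH | OC/C=C(\C)C#CC1=C(C)C[C@H](O[Si](C)(C)C(C)(C)C)CC1(C)C | intermediate
8 | C15 dienynyl acetate, C3-OTBS | CC(=O)OC/C=C(\C)C#CC1=C(C)C[C@H](O[Si](C)(C)C(C)(C)C)CC1(C)C | intermediate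
9 | C15 dienynyl acetate, free (S)-carbinol at C3 | CC(=O)OC/C=C(\C)C#CC1=C(C)C[C@H](O)CC1(C)C | intermediate
10 | (3R,5R,6R)-syn-epoxy alcohol, C11-OAc | CC(=O)OC/C=C(\C)C#C[C@@]12O[C@]1(C)C[C@H](O)CC2(C)C | intermediate
11 | (3R,5R,6R)-syn-epoxy enyne diacetate | CC(=O)OC/C=C(\C)C#C[C@@]12O[C@]1(C)C[C@H](OC(C)=O)CC2(C)C | intermediate
12 | C5 diethoxymethylsilyl ether of the allenol diacetate | CC(=O)OC/C=C(\C)C([H])=[C@]=C1C(C)(C)C[C@@H](OC(C)=O)C[C@@]1(C)O[Si](C)(OCC)OCC | intermediate
13 | (3R,5R,6S)-allenol diacetate: (2E)-5-[(2R,4R)-4-acetoxy-2-hydroxy-2,6,6-trimethylcyclohexylidene]-3-methylpenta-2,4-dien-1-yl acetate, (S) axis | CC(=O)OC/C=C(\C)C([H])=[C@]=C1C(C)(C)C[C@@H](OC(C)=O)C[C@@]1(C)O | intermediate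
14 | (3R,5R,8R)-C15 furanoid diacetate | CC(=O)OC/C=C(\C)[C@H]1C=C2C(C)(C)C[C@@H](OC(C)=O)C[C@@]2(C)O1 | intermediate
15 | C15 furanoid triphenylphosphonium tetrafluoroborate | F[B-](F)(F)F.c3ccccc3[P+](c3ccccc3)(c3ccccc3)C/C=C(\C)[C@H]1C=C2C(C)(C)C[C@@H](OC(C)=O)C[C@@]2(C)O1 | intermediate
16 | (2E,4E,6E)-2,7-dimethylocta-2,4,6-trienedial | O=C/C(C)=C/C=C/C=C(\C)C=O | starting material
17 | ethyl (2E)-4-(diethoxyphosphoryl)-2-methylbut-2-enoate | CCOC(=O)/C(C)=C/CP(=O)(OCC)OCC | starting material
18 | sodium salt of the phosphonate carbanion | [Na+].CCOC(=O)/C(C)=C/[CH-]P(=O)(OCC)OCC | intermediate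
19 | ethyl (2E,4E,6E,8E,10E)-2,6,11-trimethyl-12-oxododeca-2,4,6,8,10-pentaenoate | CCOC(=O)/C(C)=C/C=C/C(C)=C/C=C/C=C(\C)C=O | intermediate
20 | C15 furanoid allylic ylide | C(=P(c3ccccc3)(c3ccccc3)c3ccccc3)/C=C(\C)[C@H]1C=C2C(C)(C)C[C@@H](OC(C)=O)C[C@@]2(C)O1 | intermediate
21 | C30 acetoxy ethyl ester, all-E, (3R,5R,8R) | CCOC(=O)/C(C)=C/C=C/C(C)=C/C=C/C=C(C)/C=C/C=C(\C)[C@H]1C=C2C(C)(C)C[C@@H](OC(C)=O)C[C@@]2(C)O1 | intermediate
22 | C30 3,8'-diol, all-E, (3R,5R,8R) | OC/C(C)=C/C=C/C(C)=C/C=C/C=C(C)/C=C/C=C(\C)[C@H]1C=C2C(C)(C)C[C@@H](O)C[C@@]2(C)O1 | intermediate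
23 | (all-E,3R,5R,8R)-3-hydroxy-5,8-epoxy-5,8-dihydro-8'-apo-β-caroten-8'-al | C\C(C=O)=C/C=C/C(C)=C/C=C/C=C(C)/C=C/C=C(\C)[C@H]1C=C2C(C)(C)C[C@@H](O)C[C@@]2(C)O1 | target

Total step count: 15. Longest linear sequence: 14 (steps 1 to 11 and 13 to 15; step 12 is a one-step side branch).

Steps most likely to fail

1. Step 10 (key step).
- **Risk:** The gold-bound allene may open to a planar allyl cation, stabilised by the C9=C10 vinyl group, before oxygen attacks, and the axial information would then be lost. The C8–O1 bond may ionise again after closure, or the vinylallene may carbocyclise.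
- **Fallback:** It sets out from 13 and keeps the same O1–C8 bond formation but uses a halonium electrophile. N-Iodosuccinimide with NaHCO3 in CH2Cl2 at −20 °C should effect anti iodo-etherification across C7=C8, with C8 again fixed by the axis, and give the 7-iodo-2,5-dihydrofuran diacetate F1. Radical hydrodeiodination (Bu3SnH, Et3B, air, toluene, 0 °C) replaces the iodine at C7 by hydrogen without touching the allylic acetate and comes back to the route at 14.

2. Step 9.
- **Risk:** Hydrocupration of the conjugated enyne may take the wrong regiochemistry (copper at C8). The anti delivery may be incomplete, or the silane may slowly attack the acetates.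
- **Fallback:** It sets out from 11 and replaces hydrocupration and β-elimination by allenylpalladium chemistry. With Pd2(dba)3·CHCl3, P(n-Bu)3 and HCO2H/Et3N (1.1 equiv) in THF at 0 °C, zerovalent palladium attacks C8 anti to the strained C6–O bond. The σ-allenylpalladium formate loses CO2, and reductive elimination places hydrogen on C8 with retention, so the overall result is anti. The low temperature and the limited formate should let the oxirane react before the allylic acetate. The sequence comes back at 13 and makes no new compound.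

3. Step 11.
- **Risk:** The π-allyl complex may undergo elimination to a triene, the C9=C10 geometry may erode through π-σ-π isomerisation, or palladium may ionise the allylic C8–O1 bond.
- **Fallback:** It sets out from 14 and avoids palladium.
  - Methanolysis (K2CO3, MeOH, 0 °C) gives the C15 furanoid diol F2.
  - Corey-Kim type bromination (NBS, Me2S, CH2Cl2, −20 °C), which is selective for the primary allylic hydroxyl, gives the allylic bromide F3.
  - Triphenylphosphine in EtOAc at rt gives the 3-hydroxy phosphonium bromide F4.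
  - Two equivalents of NaN(SiMe3)2 and aldehyde 19 give the C30 hydroxy ester F5.
  - Reduction with i-Bu2AlH at −78 °C comes back to the route at 22.

Further compounds
F1 | step 10 | 7-iodo C15 furanoid diacetate (same spatial arrangement at C3, C5 and C8 as 14) | IC1=C2C(C)(C)C[C@@H](OC(C)=O)C[C@@]2(C)O[C@H]1/C(C)=C/COC(C)=O
F0 | step 9 | none | none
F2 | step 11 | (3R,5R,8R)-C15 furanoid diol | OC/C=C(\C)[C@H]1C=C2C(C)(C)C[C@@H](O)C[C@@]2(C)O1
F3 | step 11 | (3R,5R,8R)-C15 furanoid allylic bromide, free C3-OH | BrC/C=C(\C)[C@H]1C=C2C(C)(C)C[C@@H](O)C[C@@]2(C)O1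
F4 | step 11 | 3-hydroxy C15 furanoid triphenylphosphonium bromide | [Br-].c3ccccc3[P+](c3ccccc3)(c3ccccc3)C/C=C(\C)[C@H]1C=C2C(C)(C)C[C@@H](O)C[C@@]2(C)O1
F5 | step 11 | C30 3-hydroxy ethyl ester, all-E, (3R,5R,8R) | CCOC(=O)/C(C)=C/C=C/C(C)=C/C=C/C=C(C)/C=C/C=C(\C)[C@H]1C=C2C(C)(C)C[C@@H](O)C[C@@]2(C)O1
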